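Remark on the chemistry: the facial sense of IpcBH2 is carried over from 1-arylcycloalkenes, and that of the ruthenium transfer-hydrogenation catalyst used in two fallbacks from aryl alkyl ketones. "SEM-oxy" stands for [2-(trimethylsilyl)ethoxy]methoxy throughout.

## Analysis of the target

Target 27 is a cis-isoflavan-4-ol: a chroman whose benzo ring A carries a 5-hydroxyl and a 7-methoxyl, with a secondary hydroxyl at C4 and ring B (2'-methoxy, 4'-hydroxy, 5'-prenyl) at C3. C3 and C4 are the only stereocentres, both R, and the aryl group and the hydroxyl lie on the same face of the pyran ring. The C4 carbinol is benzylic to a ring with oxygen at both ortho positions (O1, O5) and at the para position (O7), so mild acid is enough to ionise it, after which it dehydrates or epimerises. The free 4'-phenol next to the prenyl group closes to a dimethylchroman under acid, and the prenyl alkene rules out hydrogenolysis and must not meet a borane. C3 becomes epimerisable whenever C4 is a carbonyl. The hard points are therefore telling the three ring A oxygens apart, setting two adjacent stereocentres in the cis arrangement that equilibration would not favour, and freeing two phenols at the end without acid. The strategy rests on ring A: the bonds C4a–C4 and C8a–O1 sit on neighbouring carbons and the C5 oxygen is next to C4a, which is the pattern a carbonyl group leaves when it adds across a 3-oxygenated aryne.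

## Retrosynthetic reasoning

**27 to 26.** The two phenols are released last from fluoride-labile acetal ethers in 26. Acid and hydrogenolysis are both excluded by the C4 carbinol and the prenyl group, so the ether O–CH2 bonds are the only ones cut here.

**26 to 24 and 25.** The C5'–CH2 bond is cut. The prenyl group comes from boronate 25 by cross-coupling onto the aryl bromide of 24. It is introduced after all borane chemistry, and the bromine marks C5' from the first step of the ring B branch.

**24 to 23 to 22.** The cis carbinol 24 is taken back to ketone 23 and that to the trans carbinol 22. A direct addition across a C3=C4 alkene gives only the trans relationship, so C4 is corrected by oxidation and a hindered hydride while C3 is kept.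

**22 to 20.** The C3–H and C4–O bonds are cut together, leading to the achiral isoflav-3-ene 20. The forward step is an asymmetric hydroboration that puts boron on C4 and hydrogen on C3 from one face, and so fixes the absolute configuration at C3.

**20 to 9 and 16.** This is the central disconnection: C4a–C4, C8a–O1 and O1–C2 are cut. Ring A becomes the aryne released from ortho-silylaryl triflate 9, and C2, C3, C4 and ring B come from 2-arylacrolein 16. Cutting here gives two fragments of similar size, needs no stereocontrol, and lets the C5 oxygen direct which aryne carbon takes the carbonyl oxygen.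

**9 to 7 to 3 to 2 to 1.** The triflate of 9 comes from a carbamate (7), the silicon from directed metalation of carbamate 3, and 3 from mono-ether 2 of the symmetric diol 1. The forward sequence must place silicon only on the carbon between the two non-methyl oxygens.

**16 to 15 to 13 to 12 to 11 to 10.** The methylene of 16 is removed to give arylacetaldehyde 15, the extra carbon of 15 is removed by way of enol ether 13 to aldehyde 12, and protection and bromination lead back to commercial aldehyde 10. The bromination has to go ortho to the phenol and para to the methoxyl.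

## Alternatives that were turned down

**Alternative 1:** The pyran ring would be cut at O1–C2 and C3–C4. In the forward step a chiral amine–thiourea would promote oxa-Michael addition of 2,6-dihydroxy-4-methoxybenzaldehyde A3 to the nitroalkene A2, followed by intramolecular Henry closure to the 3-aryl-3-nitrochroman-4-ol A1. This route is shorter, the aldehyde A3 is symmetric so ring A needs no differentiation, the prenyl group is present from the start, and C4 is set by the catalyst; on these points it is stronger than the chosen route. Against it, an electron-rich 1-aryl-1-nitroethene such as A2 polymerises easily, the Henry step onto a fully substituted nitronate carbon is reversible so the C4 configuration can erode, and C3 is only defined when the tertiary nitro group is removed through a planar benzylic radical under weak 1,2-induction. The chosen route offers instead a C3 centre set by reagent control on a defined alkene and a C4 centre set by a strongly biased reduction.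

**Alternative 2:** Ring B would be cut at C1'–C2', C3'–C4' and C4'–C5'. Irradiation of the α-diazo enone A5 would give a vinylketene by Wolff rearrangement, which adds methoxyacetylene A6; the vinylcyclobutenone reopens and electrocyclises to the phenol A4. The substitution pattern of ring B, prenyl group included, would be fixed by the annulation and the stereocentres would not be touched afterwards, which is an advantage. However, the C3/C4 pair must first be built on an aliphatic precursor by a separate asymmetric sequence. The diazo carbon of A5 carries a secondary alkyl group whose hydrogen can shift to the carbene in competition with the Wolff step. The prenyl alkene and the β-silyloxy group are exposed to ultraviolet light and a ketene, A6 is volatile and hard to handle, and the linear sequence is long. The chosen route buys ring B complete and spends its risk on one convergent step.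

**Alternative 3:** The cut is C2–C3. A dirhodium tetracarboxylate would turn diazo ketone A8 into a carbenoid at C3 that inserts into a C–H bond of an ortho methoxy group, closing the pyranone to the racemic isoflavanone A7. This reaches the ketone oxidation level in very few steps from a deoxybenzoin and avoids the hydroboration and reoxidation of the chosen route, so it is at least as good on step economy. Against it, attack of the carbenoid on the ether oxygen gives a five-membered oxonium ylide and a Stevens shift, and Buchner addition to either arene also competes with the six-membered insertion. A7 is racemic and has methyl on both O5 and O7, so a Lewis-acid demethylation at O5 would be needed in the presence of the prenyl group and the silyl ether, followed by a resolving reduction. The chosen route carries O5 differentiated from the first step and never exposes the prenyl group to a Lewis acid.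

Key step: step 10

## Route

**Step 1**
Reactants: 1 5-methoxyresorcinol
Product: 2 3-methoxy-5-(SEM-oxy)phenol
Conditions: SEMCl (0.9 equiv), i-Pr2NEt, CH2Cl2, 0 °C to rt
Reagents that add atoms: 2-(trimethylsilyl)ethoxymethyl chloride, C[Si](C)(C)CCOCCl
Why: O-alkylation of a phenol with an α-chloro ether; the two hydroxyls are equivalent, so only one mono-ether can form, and a deficit of chloride should leave recoverable diol rather than bis-ether as the main companion.

**Step 2**
Reactants: 2 3-methoxy-5-(SEM-oxy)phenol
Product: 3 3-methoxy-5-(SEM-oxy)phenyl N-isopropylcarbamate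
Conditions: i-PrNCO, Et3N (cat.), CH2Cl2, rt
Reagents that add atoms: isopropyl isocyanate, CC(C)N=C=O
Why: Base-catalysed addition of the phenol to an isocyanate gives the secondary carbamate, which is a strong director for metalation and is later removable under mild basic conditions.

**Step 3**
Reactants: 3 3-methoxy-5-(SEM-oxy)phenyl N-isopropylcarbamate
Product: 7 5-methoxy-3-(SEM-oxy)-2-(trimethylsilyl)phenyl N-isopropylcarbamate, via N-silyl carbamate 4 (not isolated), via aryllithium 5 (not isolated), via C-silylated N-silyl carbamate 6 (not isolated)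
Conditions: TBSOTf (1.1 equiv), TMEDA, Et2O, 0 °C to rt; n-BuLi, TMEDA, −78 °C; TMSCl, −78 °C to rt; aq NaHSO4
Reagents that add atoms: chlorotrimethylsilane, C[Si](C)(C)Cl
Why: Directed ortho-metalation: N-silylation masks the N–H, lithiation should occur at the one CH flanked by the carbamate and the acetal oxygen of the SEM ether (both better directors than methoxyl), and the silyl chloride traps the anion; the slight excess of silyl triflate is consumed by the N–H before it can activate the acetal, and the aqueous wash removes the N-silyl group.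

**Step 4**
Reactants: 7 5-methoxy-3-(SEM-oxy)-2-(trimethylsilyl)phenyl N-isopropylcarbamate
Product: 9 5-methoxy-3-(SEM-oxy)-2-(trimethylsilyl)phenyl trifluoromethanesulfonate, via silylphenol 8 (not isolated)
Conditions: Et2NH, DBU, MeCN, 40 °C; then PhNTf2, rt
Reagents that add atoms: N-phenylbis(trifluoromethanesulfonimide), O=S(=O)(N(c1ccccc1)S(=O)(=O)C(F)(F)F)C(F)(F)F
Why: The secondary carbamate fragments by E1cB loss of isocyanate, which the amine traps as a urea, and the phenoxide is triflated in the same pot; this is the standard closing sequence for ortho-silylaryl triflates.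

**Step 5**
Reactants: 10 4-hydroxy-2-methoxybenzaldehyde
Product: 11 5-bromo-4-hydroxy-2-methoxybenzaldehyde
Conditions: Br2 (1.0 equiv), NaOAc, AcOH, rt
Reagents that add atoms: bromine, BrBr
Why: Electrophilic aromatic bromination should go to C5, which is ortho to the phenol and para to the methoxyl; C3 lies between two oxygens, is more hindered and has no para donor.

**Step 6**
Reactants: 11 5-bromo-4-hydroxy-2-methoxybenzaldehyde
Product: 12 5-bromo-2-methoxy-4-(SEM-oxy)benzaldehyde
Conditions: SEMCl, i-Pr2NEt, CH2Cl2, 0 °C to rt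
Reagents that add atoms: 2-(trimethylsilyl)ethoxymethyl chloride, C[Si](C)(C)CCOCCl
Why: O-alkylation of an acidic phenol (para to the aldehyde, ortho to bromine) with the α-chloro ether.

**Step 7**
Reactants: 12 5-bromo-2-methoxy-4-(SEM-oxy)benzaldehyde
Product: 13 1-bromo-4-methoxy-5-(2-methoxyvinyl)-2-(SEM-oxy)benzene (E/Z mixture)
Conditions: Ph3P(CH2OMe)Cl, KOt-Bu, THF, 0 °C; then 12, 0 °C to rt
Reagents that add atoms: (methoxymethyl)triphenylphosphonium chloride, COC[P+](c1ccccc1)(c1ccccc1)c1ccccc1.[Cl-]
Why: Wittig reaction with the methoxymethylene ylide adds one carbon as an enol ether; the alkene geometry is irrelevant because both isomers give the same aldehyde.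

**Step 8**
Reactants: 13 1-bromo-4-methoxy-5-(2-methoxyvinyl)-2-(SEM-oxy)benzene
Product: 15 2-[5-bromo-2-methoxy-4-(SEM-oxy)phenyl]acetaldehyde, via α-mercurio aldehyde 14 (not isolated)
Conditions: Hg(OAc)2, THF/H2O (10:1), 0 °C; then aq KI
Reagents that add atoms: water, O
Why: Oxymercuration of the enol ether followed by iodide-induced demercuration hydrolyses it under near-neutral conditions, so the aryl SEM acetal never meets protic acid; the aldehyde is used crude because arylacetaldehydes self-condense.

**Step 9**
Reactants: 15 2-[5-bromo-2-methoxy-4-(SEM-oxy)phenyl]acetaldehyde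
Product: 16 2-[5-bromo-2-methoxy-4-(SEM-oxy)phenyl]acrolein
Conditions: aq HCHO (37%), pyrrolidine (10 mol%), EtCO2H (10 mol%), i-PrOH, 45 °C
Reagents that add atoms: formaldehyde, C=O
Why: Amine-catalysed α-methylenation (Mannich condensation through the enamine, then elimination of the amine); the acrolein should be used promptly because 2-arylacroleins dimerise on standing.

**Step 10**
Reactants: 9 5-methoxy-3-(SEM-oxy)-2-(trimethylsilyl)phenyl trifluoromethanesulfonate; 16 2-[5-bromo-2-methoxy-4-(SEM-oxy)phenyl]acrolein
Product: 20 3-[5-bromo-2-methoxy-4-(SEM-oxy)phenyl]-7-methoxy-5-(SEM-oxy)-2H-chromene, via aryne 17 (not isolated), via benzoxete 18 (not isolated), via ortho-quinone methide 19 (not isolated)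
Conditions: CsF (3 equiv), MeCN, rt; 9 added slowly to 16 (1.5 equiv), dilute
Reagents that add atoms: none
Why: Fluoride attacks the trimethylsilyl group of 9 and triflate leaves, giving aryne 17; the aldehyde oxygen of 16 adds to the aryne carbon remote from the SEM-oxy group (future C8a) and the aryl anion, stabilised inductively by the adjacent C–O bond, closes on the carbonyl carbon (future C4) to give benzoxete 18. Thermal 4π ring opening of 18 gives ortho-quinone methide 19, an oxatriene whose disrotatory oxa-6π electrocyclisation forms O1–C2 on the acrolein methylene and closes the six-membered pyran ring with rearomatisation of ring A. The closest known reaction type is the fluoride-induced annulation of arynes with α,β-unsaturated aldehydes to 2H-chromenes, and the insertion of arynes into the carbonyl group of formamides proceeds through the same benzoxete. No stereocentre survives in 20, since the sp3 carbon of 18 becomes trigonal again. The step needs regioselective addition to the unsymmetrical aryne, and this is secured by the C5 oxygen next to one aryne carbon, which polarises the strained bond; the 7-methoxyl is too remote to interfere. It also needs the intramolecular electrocyclisation to outrun capture of 19 by a second aryne, which slow aryne release, dilution and an excess of 16 should ensure. The 2-arylacrolein has no α-hydrogen and cannot enolise, and its α-aryl group ends up directly as the C3 substituent. The aryl bromide and both SEM ethers are inert to CsF at room temperature.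

**Step 11**
Reactants: 20 3-[5-bromo-2-methoxy-4-(SEM-oxy)phenyl]-7-methoxy-5-(SEM-oxy)-2H-chromene
Product: 22 (3R,4S)-3-[5-bromo-2-methoxy-4-(SEM-oxy)phenyl]-7-methoxy-5-(SEM-oxy)chroman-4-ol (trans), via chromanylborane 21 (not isolated)
Conditions: IpcBH2 [from (1S)-(−)-α-pinene, prepared separately], THF, −25 to 0 °C; then NaOH, H2O2, 0 °C
Reagents that add atoms: hydrogen peroxide, OO
Why: Asymmetric hydroboration–oxidation of a trisubstituted aryl alkene: boron goes to the less substituted C4 and hydrogen to C3 in a syn addition, the isopinocampheyl group selects the face (sense assigned by analogy with 1-arylcyclohexenes), and oxidation with retention gives the trans carbinol and with it the 3R centre.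

**Step 12**
Reactants: 22 (3R,4S)-3-[5-bromo-2-methoxy-4-(SEM-oxy)phenyl]-7-methoxy-5-(SEM-oxy)chroman-4-ol
Product: 23 (3R)-3-[5-bromo-2-methoxy-4-(SEM-oxy)phenyl]-7-methoxy-5-(SEM-oxy)chroman-4-one
Conditions: Dess–Martin periodinane, NaHCO3, CH2Cl2, 0 °C; crude ketone used at once
Reagents that add atoms: none
Why: Buffered Dess–Martin oxidation of a benzylic secondary alcohol under non-basic conditions; C3 is now α to a ketone and benzylic, so the ketone is neither chromatographed nor stored.

**Step 13**
Reactants: 23 (3R)-3-[5-bromo-2-methoxy-4-(SEM-oxy)phenyl]-7-methoxy-5-(SEM-oxy)chroman-4-one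
Product: 24 (3R,4R)-3-[5-bromo-2-methoxy-4-(SEM-oxy)phenyl]-7-methoxy-5-(SEM-oxy)chroman-4-ol (cis)
Conditions: LiBH(s-Bu)3, THF, −78 °C; aq NH4Cl
Reagents that add atoms: none
Why: Diastereoselective reduction with a hindered trialkylborohydride: the hydride should approach along the equatorial trajectory of the half-chair that has the C3 aryl group equatorial, which places the new hydroxyl axial and cis to the aryl group; at −78 °C reduction should be faster than enolisation.

**Step 14**
Reactants: 24 (3R,4R)-3-[5-bromo-2-methoxy-4-(SEM-oxy)phenyl]-7-methoxy-5-(SEM-oxy)chroman-4-ol; 25 prenylboronic acid pinacol ester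
Product: 26 (3R,4R)-7-methoxy-3-[2-methoxy-5-(3-methylbut-2-en-1-yl)-4-(SEM-oxy)phenyl]-5-(SEM-oxy)chroman-4-ol
Conditions: PdCl2(IPent)(3-chloropyridine) (IPent = 1,3-bis[2,6-di(pentan-3-yl)phenyl]imidazol-2-ylidene), aq KOH, THF, 70 °C
Reagents that add atoms: none
Why: Suzuki–Miyaura coupling of an aryl bromide with an allylic boronate; the very bulky carbene ligand is expected to force reductive elimination from the σ-allyl complex bound through the CH2 terminus, giving the linear prenyl arene rather than the 1,1-dimethylallyl isomer.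

**Step 15**
Reactants: 26 (3R,4R)-7-methoxy-3-[2-methoxy-5-(3-methylbut-2-en-1-yl)-4-(SEM-oxy)phenyl]-5-(SEM-oxy)chroman-4-ol
Product: 27 (3R,4R)-3-[4-hydroxy-2-methoxy-5-(3-methylbut-2-en-1-yl)phenyl]-7-methoxychromane-4,5-diol
Conditions: TBAF, ethylenediamine, DMPU, 60 °C; aq NH4Cl
Reagents that add atoms: none
Why: Fluoride-induced SEM cleavage (attack at silicon, loss of ethylene, collapse of the hemiacetal anion to the phenoxide); no acid is present, so the C4 carbinol is not ionised and the prenyl phenol does not cyclise, and the diamine scavenges formaldehyde before it can hydroxymethylate ring A.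

## Compound list

1 | 5-methoxyresorcinol | COc1cc(O)cc(O)c1 | starting material
2 | 3-methoxy-5-(SEM-oxy)phenol | COc1cc(O)cc(OCOCC[Si](C)(C)C)c1 | intermediate
3 | 3-methoxy-5-(SEM-oxy)phenyl N-isopropylcarbamate | COc1cc(OC(=O)NC(C)C)cc(OCOCC[Si](C)(C)C)c1 | intermediate
4 | 3-methoxy-5-(SEM-oxy)phenyl N-(tert-butyldimethylsilyl)-N-isopropylcarbamate (not isolated) | COc1cc(OC(=O)N(C(C)C)[Si](C)(C)C(C)(C)C)cc(OCOCC[Si](C)(C)C)c1 | intermediate
5 | 2-lithio derivative of 4, lithium between the carbamate and SEM-oxy groups (not isolated) | COc1cc(OC(=O)N(C(C)C)[Si](C)(C)C(C)(C)C)c([Li])c(OCOCC[Si](C)(C)C)c1 | intermediate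
6 | 5-methoxy-3-(SEM-oxy)-2-(trimethylsilyl)phenyl N-(tert-butyldimethylsilyl)-N-isopropylcarbamate (not isolated) | COc1cc(OC(=O)N(C(C)C)[Si](C)(C)C(C)(C)C)c([Si](C)(C)C)c(OCOCC[Si](C)(C)C)c1 | intermediate
7 | 5-methoxy-3-(SEM-oxy)-2-(trimethylsilyl)phenyl N-isopropylcarbamate | COc1cc(OC(=O)NC(C)C)c([Si](C)(C)C)c(OCOCC[Si](C)(C)C)c1 | intermediate
8 | 5-methoxy-3-(SEM-oxy)-2-(trimethylsilyl)phenol (not isolated) | COc1cc(O)c([Si](C)(C)C)c(OCOCC[Si](C)(C)C)c1 | intermediate
9 | 5-methoxy-3-(SEM-oxy)-2-(trimethylsilyl)phenyl trifluoromethanesulfonate | COc1cc(OCOCC[Si](C)(C)C)c([Si](C)(C)C)c(OS(=O)(=O)C(F)(F)F)c1 | intermediate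
10 | 4-hydroxy-2-methoxybenzaldehyde | COc1cc(O)ccc1C=O | starting material
11 | 5-bromo-4-hydroxy-2-methoxybenzaldehyde | COc1cc(O)c(Br)cc1C=O | intermediate
12 | 5-bromo-2-methoxy-4-(SEM-oxy)benzaldehyde | COc1cc(OCOCC[Si](C)(C)C)c(Br)cc1C=O | intermediate
13 | 1-bromo-4-methoxy-5-(2-methoxyvinyl)-2-(SEM-oxy)benzene, E/Z mixture | COC=Cc1cc(Br)c(OCOCC[Si](C)(C)C)cc1OC | intermediate
14 | 2-(acetoxymercurio)-2-[5-bromo-2-methoxy-4-(SEM-oxy)phenyl]acetaldehyde (not isolated) | CC(=O)O[Hg]C(C=O)c1cc(Br)c(OCOCC[Si](C)(C)C)cc1OC | intermediate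
15 | 2-[5-bromo-2-methoxy-4-(SEM-oxy)phenyl]acetaldehyde | O=CCc1cc(Br)c(OCOCC[Si](C)(C)C)cc1OC | intermediate
16 | 2-[5-bromo-2-methoxy-4-(SEM-oxy)phenyl]acrolein | C=C(C=O)c1cc(Br)c(OCOCC[Si](C)(C)C)cc1OC | intermediate
17 | 5-methoxy-3-(SEM-oxy)benzyne (not isolated) | COC1=CC#CC(OCOCC[Si](C)(C)C)=C1 | intermediate
18 | 2-{1-[5-bromo-2-methoxy-4-(SEM-oxy)phenyl]vinyl}-5-methoxy-3-(SEM-oxy)-2H-benzoxete, racemic (not isolated) | COc1cc(OCOCC[Si](C)(C)C)c2c(c1)OC2C(=C)c1cc(Br)c(OCOCC[Si](C)(C)C)cc1OC | intermediate
19 | 6-{2-[5-bromo-2-methoxy-4-(SEM-oxy)phenyl]prop-2-en-1-ylidene}-3-methoxy-5-(SEM-oxy)cyclohexa-2,4-dien-1-one (not isolated) | COC1=CC(=O)C(=CC(=C)c2cc(Br)c(OCOCC[Si](C)(C)C)cc2OC)C(OCOCC[Si](C)(C)C)=C1 | intermediate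
20 | 3-[5-bromo-2-methoxy-4-(SEM-oxy)phenyl]-7-methoxy-5-(SEM-oxy)-2H-chromene | COc1cc(OCOCC[Si](C)(C)C)c2c(c1)OCC(c1cc(Br)c(OCOCC[Si](C)(C)C)cc1OC)=C2 | intermediate
21 | (3R)-3-aryl-4-[hydrido(isopinocampheyl)boryl]chroman from 20, boron trans to the aryl group (not isolated) | COc1cc(OCOCC[Si](C)(C)C)c2c(c1)OC[C@@H](c1cc(Br)c(OCOCC[Si](C)(C)C)cc1OC)[C@@H]2B[C@H]1C[C@H]2C[C@@H]([C@@H]1C)C2(C)C | intermediate
22 | (3R,4S)-3-[5-bromo-2-methoxy-4-(SEM-oxy)phenyl]-7-methoxy-5-(SEM-oxy)chroman-4-ol (trans) | COc1cc(OCOCC[Si](C)(C)C)c2c(c1)OC[C@@H](c1cc(Br)c(OCOCC[Si](C)(C)C)cc1OC)[C@@H]2O | intermediate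
23 | (3R)-3-[5-bromo-2-methoxy-4-(SEM-oxy)phenyl]-7-methoxy-5-(SEM-oxy)chroman-4-one | COc1cc(OCOCC[Si](C)(C)C)c2c(c1)OC[C@@H](c1cc(Br)c(OCOCC[Si](C)(C)C)cc1OC)C2=O | intermediate
24 | (3R,4R)-3-[5-bromo-2-methoxy-4-(SEM-oxy)phenyl]-7-methoxy-5-(SEM-oxy)chroman-4-ol (cis) | COc1cc(OCOCC[Si](C)(C)C)c2c(c1)OC[C@@H](c1cc(Br)c(OCOCC[Si](C)(C)C)cc1OC)[C@H]2O | intermediate
25 | prenylboronic acid pinacol ester | CC(C)=CCB1OC(C)(C)C(C)(C)O1 | starting material
26 | (3R,4R)-7-methoxy-3-[2-methoxy-5-(3-methylbut-2-en-1-yl)-4-(SEM-oxy)phenyl]-5-(SEM-oxy)chroman-4-ol | COc1cc(OCOCC[Si](C)(C)C)c2c(c1)OC[C@@H](c1cc(CC=C(C)C)c(OCOCC[Si](C)(C)C)cc1OC)[C@H]2O | intermediate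
27 | (3R,4R)-3-[4-hydroxy-2-methoxy-5-(3-methylbut-2-en-1-yl)phenyl]-7-methoxychromane-4,5-diol | COc1cc(O)c2c(c1)OC[C@@H](c1cc(CC=C(C)C)c(O)cc1OC)[C@H]2O | target

## Step count and least certain steps

Total: 15 steps. Longest linear sequence: 11 steps (steps 5 to 15); the ring A branch (steps 1 to 4) joins at step 10.

**Step 10 (key step).** Three processes could divert the aryne: [4+2] addition across the styrene unit of 16 (vinyl group plus the free ortho position of ring B), addition of a second aryne to ortho-quinone methide 19, and hetero-Diels–Alder addition across the enal leading to the 4H-chromene isomer. Fluoride could also oligomerise the acrolein. Fallback, from 9 and 15 back to 20: the aryne from 9 is trapped with DMF (CsF, then water), a far better oxygen nucleophile, to give 2-hydroxy-4-methoxy-6-(SEM-oxy)benzaldehyde F1. Aldehyde 15 is oxidised (NaClO2, NaH2PO4, 2-methyl-2-butene) to 2-[5-bromo-2-methoxy-4-(SEM-oxy)phenyl]acetic acid F2. Perkin condensation of F1 with F2 (Ac2O, Et3N, 110 °C) gives the 3-arylcoumarin F3, LiAlH4 at 0 °C opens it to the (Z)-allylic alcohol phenol F4, and Mitsunobu etherification (PPh3, DIAD) closes the pyran ring to 20.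

**Step 11.** The SEM-oxy group at C5 is peri to C4, where the bulky borane must bond, so the addition may be slow and the facial selectivity lower than with simple 1-arylcycloalkenes; boron going to C3 is a lesser concern. Fallback, from 20 back to 24: hydroboration with BH3·SMe2 and oxidation gives the racemic trans-3-[5-bromo-2-methoxy-4-(SEM-oxy)phenyl]-7-methoxy-5-(SEM-oxy)chroman-4-ol F5, and Dess–Martin oxidation gives the racemic 3-[5-bromo-2-methoxy-4-(SEM-oxy)phenyl]-7-methoxy-5-(SEM-oxy)chroman-4-one F6. Asymmetric transfer hydrogenation with RuCl(p-cymene)[(R,R)-TsDPEN] in HCO2H/Et3N then reduces the 3R ketone faster while the enantiomers interconvert through the enol. This dynamic kinetic resolution is established for isoflavanones and should give cis alcohol 24 directly.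

**Step 12.** Enolisation of the α-aryl ketone during oxidation, work-up or handling would erode the configuration at C3, and step 13 would pass that loss on. Fallback, from 23 back to 24: the ketone, whatever its enantiomeric purity, is reduced by the same ruthenium transfer hydrogenation with dynamic kinetic resolution instead of LiBH(s-Bu)3, so its configurational integrity no longer matters.

**Step 14.** Allyl transposition at palladium would give coupling through the tertiary terminus (a 1,1-dimethylallyl arene), and the arylpalladium intermediate could oxidise the C4 alkoxide by β-hydride elimination with loss of bromine. Fallback, from 24 back to 26: coupling with allylboronic acid pinacol ester (Pd(PPh3)4, CsF, THF, reflux), where both allyl termini are the same, gives (3R,4R)-3-[5-allyl-2-methoxy-4-(SEM-oxy)phenyl]-7-methoxy-5-(SEM-oxy)chroman-4-ol F7. Cross-metathesis with 2-methyl-2-butene and second-generation Grubbs catalyst then converts the allyl group into the prenyl group of 26.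

**Step 15.** The SEM ether at C5 is hindered, and heating the phenoxide next to the C4 carbinol hard enough to cleave it may cause loss of the C4 hydroxyl through the phenoxide or attack of released formaldehyde on ring A. Fallback, from 20 to 27: the SEM groups are removed at the chromene stage, where no carbinol is present and forcing conditions are tolerated (TBAF, ethylenediamine, DMPU, 90 °C), giving 3-(5-bromo-4-hydroxy-2-methoxyphenyl)-7-methoxy-2H-chromen-5-ol F8. This is silylated (TBSCl, imidazole, DMF) to the bis-silyl ether F9. Steps 11 to 13 are repeated on F9, with NaBO3·4H2O as the mild oxidant in the hydroboration, giving the trans alcohol F10, the ketone F11 and the cis alcohol F12. Coupling of F12 with 25 under the conditions of step 14, whose warm aqueous KOH should also hydrolyse both aryl silyl ethers, gives 27; any remaining silyl ether is removed with TBAF at 0 °C.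

## Further compounds

F1 | step 10 | 2-hydroxy-4-methoxy-6-(SEM-oxy)benzaldehyde | COc1cc(O)c(C=O)c(OCOCC[Si](C)(C)C)c1
F2 | step 10 | 2-[5-bromo-2-methoxy-4-(SEM-oxy)phenyl]acetic acid | OC(=O)Cc1cc(Br)c(OCOCC[Si](C)(C)C)cc1OC
F3 | step 10 | 3-[5-bromo-2-methoxy-4-(SEM-oxy)phenyl]-7-methoxy-5-(SEM-oxy)-2H-chromen-2-one | COc1cc(OCOCC[Si](C)(C)C)c2cc(-c3cc(Br)c(OCOCC[Si](C)(C)C)cc3OC)c(=O)oc2c1
F4 | step 10 | (Z)-2-[5-bromo-2-methoxy-4-(SEM-oxy)phenyl]-3-[2-hydroxy-4-methoxy-6-(SEM-oxy)phenyl]prop-2-en-1-ol | COc1cc(O)c(/C=C(\CO)c2cc(Br)c(OCOCC[Si](C)(C)C)cc2OC)c(OCOCC[Si](C)(C)C)c1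
F5 | step 11 | racemic trans-3-[5-bromo-2-methoxy-4-(SEM-oxy)phenyl]-7-methoxy-5-(SEM-oxy)chroman-4-ol (3R*,4S*) | COc1cc(OCOCC[Si](C)(C)C)c2c(c1)OCC(c1cc(Br)c(OCOCC[Si](C)(C)C)cc1OC)C2O
F6 | step 11 | racemic 3-[5-bromo-2-methoxy-4-(SEM-oxy)phenyl]-7-methoxy-5-(SEM-oxy)chroman-4-one | COc1cc(OCOCC[Si](C)(C)C)c2c(c1)OCC(c1cc(Br)c(OCOCC[Si](C)(C)C)cc1OC)C2=O
F0 | step 12 | none | none
F7 | step 14 | (3R,4R)-3-[5-allyl-2-methoxy-4-(SEM-oxy)phenyl]-7-methoxy-5-(SEM-oxy)chroman-4-ol | COc1cc(OCOCC[Si](C)(C)C)c2c(c1)OC[C@@H](c1cc(CC=C)c(OCOCC[Si](C)(C)C)cc1OC)[C@H]2O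
F8 | step 15 | 3-(5-bromo-4-hydroxy-2-methoxyphenyl)-7-methoxy-2H-chromen-5-ol | COc1cc(O)c2c(c1)OCC(c1cc(Br)c(O)cc1OC)=C2
F9 | step 15 | 3-[5-bromo-4-(tert-butyldimethylsilyloxy)-2-methoxyphenyl]-5-(tert-butyldimethylsilyloxy)-7-methoxy-2H-chromene | COc1cc(O[Si](C)(C)C(C)(C)C)c2c(c1)OCC(c1cc(Br)c(O[Si](C)(C)C(C)(C)C)cc1OC)=C2
F10 | step 15 | (3R,4S)-3-[5-bromo-4-(tert-butyldimethylsilyloxy)-2-methoxyphenyl]-5-(tert-butyldimethylsilyloxy)-7-methoxychroman-4-ol | COc1cc(O[Si](C)(C)C(C)(C)C)c2c(c1)OC[C@@H](c1cc(Br)c(O[Si](C)(C)C(C)(C)C)cc1OC)[C@@H]2O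
F11 | step 15 | (3R)-3-[5-bromo-4-(tert-butyldimethylsilyloxy)-2-methoxyphenyl]-5-(tert-butyldimethylsilyloxy)-7-methoxychroman-4-one | COc1cc(O[Si](C)(C)C(C)(C)C)c2c(c1)OC[C@@H](c1cc(Br)c(O[Si](C)(C)C(C)(C)C)cc1OC)C2=O
F12 | step 15 | (3R,4R)-3-[5-bromo-4-(tert-butyldimethylsilyloxy)-2-methoxyphenyl]-5-(tert-butyldimethylsilyloxy)-7-methoxychroman-4-ol | COc1cc(O[Si](C)(C)C(C)(C)C)c2c(c1)OC[C@@H](c1cc(Br)c(O[Si](C)(C)C(C)(C)C)cc1OC)[C@H]2O
A1 | alternative 1 | 3-[4-(tert-butyldimethylsilyloxy)-2-methoxy-5-prenylphenyl]-7-methoxy-3-nitrochromane-4,5-diol, C4 configured as in the target, C3 epimers | COc1cc(O)c2c(c1)OCC(c1cc(CC=C(C)C)c(O[Si](C)(C)C(C)(C)C)cc1OC)([N+](=O)[O-])[C@H]2O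
A2 | alternative 1 | 1-[4-(tert-butyldimethylsilyloxy)-2-methoxy-5-prenylphenyl]-1-nitroethene | C=C([N+](=O)[O-])c1cc(CC=C(C)C)c(O[Si](C)(C)C(C)(C)C)cc1OC
A3 | alternative 1 | 2,6-dihydroxy-4-methoxybenzaldehyde | COc1cc(O)c(C=O)c(O)c1
A4 | alternative 2 | (3R,4R)-target as its 4,5-bis(tert-butyldimethylsilyl) ether with free 4'-hydroxyl | COc1cc(O[Si](C)(C)C(C)(C)C)c2c(c1)OC[C@@H](c1cc(CC=C(C)C)c(O)cc1OC)[C@H]2O[Si](C)(C)C(C)(C)C
A5 | alternative 2 | 1-[(3R,4R)-4,5-bis(tert-butyldimethylsilyloxy)-7-methoxychroman-3-yl]-1-diazo-7-methylocta-3,6-dien-2-one | COc1cc(O[Si](C)(C)C(C)(C)C)c2c(c1)OC[C@@H](C(=[N+]=[N-])C(=O)C=CCC=C(C)C)[C@H]2O[Si](C)(C)C(C)(C)C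
A6 | alternative 2 | methoxyacetylene | COC#C
A7 | alternative 3 | racemic 3-[4-(tert-butyldimethylsilyloxy)-2-methoxy-5-prenylphenyl]-5,7-dimethoxychroman-4-one | COc1cc(OC)c2c(c1)OCC(c1cc(CC=C(C)C)c(O[Si](C)(C)C(C)(C)C)cc1OC)C2=O
A8 | alternative 3 | 2-[4-(tert-butyldimethylsilyloxy)-2-methoxy-5-prenylphenyl]-2-diazo-1-(2,4,6-trimethoxyphenyl)ethanone | COc1cc(OC)c(C(=O)C(=[N+]=[N-])c2cc(CC=C(C)C)c(O[Si](C)(C)C(C)(C)C)cc2OC)c(OC)c1
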